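## Structural features

The target is an achiral bibenzyl. Ring A and ring B are joined by a CH2CH2 bridge, and three 4-hydroxybenzyl groups are attached through diarylmethane CH2 links. The positions of ring A are written a1 to a6 here: a1 bears OMe, a2 H, a3 OH, a4 a 4-hydroxybenzyl group, a5 the bridge and a6 the second 4-hydroxybenzyl group. Three carbon substituents therefore sit on adjacent ring positions. Ring B is 1,2,4-trisubstituted: the third 4-hydroxybenzyl group is ortho to the bridge and the ring B hydroxyl is para to that benzyl group. There is no stereocentre, so no stereochemical relationship has to be set. The fragile parts are the four free phenols beside one methyl ether, the electron-rich resorcinol-type ring A (easily oxidised in base and air) and the three doubly benzylic methylenes. The real difficulty is regiochemical: the contiguous a4/a5/a6 carbon triad on an arene whose two oxygens must end up different. The key step uses the fact that the chain benzyl CH2–a4–a3–a2–a1–a6–benzyl CH2 is a 1,7-diarylheptane-3,5-dione with both oxygens in place, so only a5, the carbon that carries the bridge, has to be inserted.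

## Logic of the disconnections

18 from 17. The four aryl O–CH2Ph bonds are cut. All four free phenols are released in one neutral, reductive operation that leaves the aryl methyl ether alone. The gain is that every earlier step handles a single, robust protecting group. The demand is that nothing else reducible is present at the end and that no earlier step uses heterogeneous hydrogenation.

17 from 16. The O–CH3 bond at a1 is cut. Compound 16 has a mirror plane through a2 and a5, so methylation of either hydroxyl gives 17 and no regiochemical question arises. The gain is that the annulation may deliver a symmetric product. The demand is that the alkylation stops after one methyl group, which is a statistical problem and calls for a limiting amount of the methylating agent and recycling of 16.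

16 from 4 and 13. The a5–a6 bond is cut first (retro-aldol with rehydration, through 15 to 14), then the a4–a5 bond (retro-acylation). Taking a5 out leaves a symmetric seven-carbon chain that already holds both oxygens and both benzyl arms, and a5 leaves with the bridge and the whole of ring B. A pentasubstituted arene is thus reduced to a symmetric acyclic dione and a linear amide. The forward step must acylate the dianion of 4 at a terminal carbon and then close the ring from a6 onto a5 and not in the competing mode.

13 from 12, and 12 from 10 and 11. The amide C–N bond is cut, then the bond between ring B and the first chain carbon. The three-carbon acyl chain is brought in saturated and at the ester oxidation level, so no alkene has to be hydrogenated beside benzyl ethers. The forward coupling must join an sp3 zinc reagent to an electron-rich, ortho-substituted aryl bromide.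

10 from 9, and 9 from 6 and 8 (8 from 7). The benzylic C–O bond is cut, then the bond between the carbinol carbon and the outer ring. The formyl and bromo positions of 6 fix the 1,2,4-pattern of ring B without any aromatic substitution. The aryl magnesium reagent must add to the aldehyde faster than it exchanges with the aryl bromide, and the carbinol must ionise and be reduced without loss of benzyl ethers.

6 from 5. The O–benzyl bond is cut. The phenol must be masked before the organometallic steps, with the same group that is used everywhere else.

4 from 1 and 2 (through 3). The two CH2–CH2 bonds between chain carbons 1/2 and 6/7 are cut. The same dianion reactivity that drives the key step builds the dione from two purchased pieces. The second deprotonation must take place at the remaining methyl group of 3 and not at its substituted methylene.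

## Other disconnections considered

Alternative 1: The cut is made at the bond from a5 to the first bridge carbon and at the bond from a6 to its benzylic carbon, so ring A appears as an a5/a6 aryne inserted into the C–C bond of a β-keto ester. In the forward sense CsF would release the aryne from silyl triflate A1. The enolate carbon of keto ester A2 would add at a5, the a6 aryl anion would close onto the ketone, and fragmentation of the benzocyclobutenoxide would give A3.
- In its favour: two C–C bonds to neighbouring ring carbons are made in one mild operation. The methoxy group at a1 polarises the aryne and directs the nucleophile to a5. There is no second cyclisation mode. The two ring A oxygens differ from the outset, so the statistical methylation of step 8 has no counterpart. On these three points it is the better plan.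
- Against it here: A1 is itself a pentasubstituted benzene that already carries the a4 benzyl group, so the hard part of ring A is only moved into the precursor. The nucleophile must enter at a5 next to that benzyl group, where steric and polar preferences oppose each other. A3 still lacks ring B: the aroyl group must be reduced to a benzyl group and the acetate arm turned into the bridge (reduction to the aldehyde, addition of the aryl metal derived from 10, deoxygenation).
- Comparison: structurally the chosen plan brings in all of ring B with a5 and leaves only methylation and deprotection, while A3 needs about five further operations. Mechanistically the aryne insertion is under kinetic polar control, whereas the chosen annulation depends on which of two aldol closures is taken, so the alternative is the more predictable in regiochemistry. In step economy the chosen plan is clearly the shorter, because preparing A1 alone should take more steps than the whole chosen route up to 16.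

Alternative 2: The cut removes the three bonds between the benzylic carbons and the three outer phenol rings. In the forward sense an excess of 8 would add to the three formyl groups of trialdehyde A4 to give tris(diarylcarbinol) A5 as a mixture of diastereomers. All carbinol centres would then be removed by threefold ionic hydrogenation before the final hydrogenolysis.
- In its favour: it uses the same pair of reactions that the chosen route uses once for ring B (steps 3 and 4), both very dependable. Every position is defined by a formyl group, and the OMe/OBn difference on ring A is built in. In certainty of the key step and in the absence of a statistical step it is the better plan; the endgame is equal.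
- Against it here: A4 is a bibenzyl with two formyl groups flanking the bridge on ring A and a third on ring B, and its preparation (bibenzyl construction, twofold formylation of hindered positions, differentiation of the oxygens) is long and linear. The two ring A aldehydes are di-ortho-substituted, so complete threefold addition needs forcing. The threefold ionisation places diarylmethyl cations next to tethered electron-rich rings, so intramolecular Friedel–Crafts closure (for example of the a6 cation onto ring B to a seven-membered ring) competes with hydride capture.
- Comparison: structurally the alternative hangs the periphery on a preformed core, while the chosen plan forms the core from the periphery. Mechanistically it is the safer of the two. In step economy it is the weaker: the chosen route reaches the full skeleton in seven steps from purchased materials, and the alternative should spend at least as many on A4 alone.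

Alternative 3: The cut removes a4–CH2, a6–CH2 and the bond from a5 to the bridge at once. In the forward sense iodoarene A6, two equivalents of 2 and styrene A7 would be combined with Pd(OAc)2, a triarylphosphine, norbornene and Cs2CO3. Oxidative addition, norbornene insertion and ortho palladation would be followed by benzylation of both ortho positions through tetravalent palladium intermediates. Norbornene would then be extruded and the aryl palladium species intercepted by A7 in a Heck reaction to give stilbene A8.
- In its favour: three bonds and the complete carbon skeleton arise in one operation from pieces that are simple (A6), already in the route (2) or one vinylation away from 10 (A7). The oxygen pattern is differentiated from the start. One hydrogenation would reduce the alkene and remove all five benzyl ethers. In step economy it is the best of the plans considered, about two steps shorter than the chosen route.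
- Against it here: both ortho C–H bonds of A6 lie between the iodine and a meta alkoxy group, the pattern for which ortho palladation and the second norbornene cycle are slowest. Benzyl chlorides are less established than primary alkyl iodides as ortho-alkylating partners and can react with the styrene or with themselves. The terminating Heck reaction must occur on a di-ortho-substituted aryl palladium species with an ortho-substituted styrene.
- Comparison: structurally both plans make the bonds at a4, a5 and a6 in the key step, three in the alternative and two in the chosen plan (a4–CH2 and a6–CH2 are brought in). Mechanistically the alternative needs five organometallic events to run in the right order with nothing that can be isolated and corrected, whereas the chosen annulation passes through 14, which can be isolated if the telescoped closure fails. On regiochemical certainty the alternative is the better; on reagent cost and ease of scale-up the chosen plan is the better.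

Key step: step 7

Remark: 11 is used as its commercial THF solution. Compounds 9, 14 and 15 are racemic or diastereomeric mixtures whose stereocentres are destroyed within the route, so no stereodescriptor is needed. The structures of 4, 13 and 16 map onto the target atom for atom. The design change lies in the way to them: no alkene is formed while benzyl ethers are present.

## Route

Step 1
Reactants: 1 acetylacetone (pentane-2,4-dione); 2 4-(benzyloxy)benzyl chloride (2 equiv in all)
Product: 4 1,7-bis[4-(benzyloxy)phenyl]heptane-3,5-dione, via monoalkylated dione 3 (not isolated)
Conditions: LiN(iPr)2 (2.1 equiv), THF, 0 °C; 2 (1.0 equiv), 0 °C; LiN(iPr)2 (1.1 equiv), 0 °C; 2 (1.0 equiv), 0 → 25 °C; aq NH4Cl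
Reagents that add atoms: none
Why: Terminal alkylation of a 1,3-diketone dianion, run twice in one flask; the central carbon is masked as the enolate, so the benzylic chloride meets only the terminal carbanion. The third equivalent of base should remove a proton from the remaining methyl group of 3 and not from its substituted methylene, which gives the symmetric dione without any alkene intermediate.

Step 2
Reactants: 5 2-bromo-4-hydroxybenzaldehyde
Product: 6 4-(benzyloxy)-2-bromobenzaldehyde
Conditions: BnBr, K2CO3, DMF, 25 °C
Reagents that add atoms: benzyl bromide, BrCc1ccccc1
Why: Williamson ether synthesis on a phenol made acidic by the para formyl group; the benzyl ether protects the phenol from the organometallic steps and is the group used on every other phenol.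

Step 3
Reactants: 6 4-(benzyloxy)-2-bromobenzaldehyde; 7 1-(benzyloxy)-4-bromobenzene
Product: 9 [4-(benzyloxy)-2-bromophenyl][4-(benzyloxy)phenyl]methanol (racemic), via 4-(benzyloxy)phenylmagnesium bromide 8 (not isolated)
Conditions: 7, Mg, I2 (cat.), THF, reflux; then 6, THF, 0 °C; aq NH4Cl
Reagents that add atoms: none
Why: Grignard addition to an aldehyde, which at 0 °C is far faster than halogen–magnesium exchange at the aryl bromide of 6. The new carbinol centre is formed racemic and is removed in step 4.

Step 4
Reactants: 9 [4-(benzyloxy)-2-bromophenyl][4-(benzyloxy)phenyl]methanol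
Product: 10 4-(benzyloxy)-1-[4-(benzyloxy)benzyl]-2-bromobenzene
Conditions: Et3SiH (3 equiv), CF3CO2H (5 equiv), CH2Cl2, 0 °C
Reagents that add atoms: none
Why: Ionic hydrogenation; the carbinol ionises readily to a diarylmethyl cation stabilised by a para oxygen on each ring and is trapped by hydride from the silane. The aryl bromide and the aryl benzyl ethers should survive brief exposure to the acid at 0 °C.

Step 5
Reactants: 10 4-(benzyloxy)-1-[4-(benzyloxy)benzyl]-2-bromobenzene; 11 3-ethoxy-3-oxopropylzinc bromide (1.5 equiv)
Product: 12 ethyl 3-{5-(benzyloxy)-2-[4-(benzyloxy)benzyl]phenyl}propanoate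
Conditions: Pd(OAc)2 (3 mol %), SPhos (2-dicyclohexylphosphino-2',6'-dimethoxybiphenyl, 6 mol %), THF, 60 °C
Reagents that add atoms: none
Why: Negishi sp2–sp3 coupling; the electron-rich biaryl phosphine helps zerovalent palladium insert into the hindered, electron-rich C–Br bond, and the ester-chelated zinc homoenolate resists β-hydride elimination. The chain arrives saturated, so no hydrogenation beside benzyl ethers is needed.

Step 6
Reactants: 12 ethyl 3-{5-(benzyloxy)-2-[4-(benzyloxy)benzyl]phenyl}propanoate
Product: 13 3-{5-(benzyloxy)-2-[4-(benzyloxy)benzyl]phenyl}-N-methoxy-N-methylpropanamide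
Conditions: MeNH(OMe)·HCl (1.5 equiv), iPrMgCl (3.0 equiv), THF, −20 → 0 °C
Reagents that add atoms: N,O-dimethylhydroxylamine hydrochloride, CNOC.Cl
Why: Direct aminolysis of the ester by the magnesium amide of N,O-dimethylhydroxylamine; the chelated tetrahedral adduct does not release a ketone, so excess iPrMgCl causes no over-addition.

Step 7
Reactants: 4 1,7-bis[4-(benzyloxy)phenyl]heptane-3,5-dione (2.0 equiv); 13 3-{5-(benzyloxy)-2-[4-(benzyloxy)benzyl]phenyl}-N-methoxy-N-methylpropanamide (1.0 equiv)
Product: 16 4,6-bis[4-(benzyloxy)benzyl]-5-(2-{5-(benzyloxy)-2-[4-(benzyloxy)benzyl]phenyl}ethyl)benzene-1,3-diol, via triketone 14 (not isolated), via cyclic aldol 15 (not isolated)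
Conditions: 4, LiN(iPr)2 (4.1 equiv), THF, −78 → 0 °C; 13, −78 → 0 °C; AcOH (4.5 equiv), 0 °C; DBU (6 equiv), 60 °C, Ar; then 2 M HCl, 25 °C
Reagents that add atoms: none
Why: Two equivalents of LiN(iPr)2 remove first the proton at the central carbon (a2) and then one at a flanking methylene (a4) of 4; the second, non-stabilised carbanion is the more nucleophilic site and attacks the amide carbonyl of 13 (the future a5), and the lithium-chelated N,O-acetal resists over-addition until acetic acid releases triketone 14. The closest known reaction types are the terminal acylation of 1,3-diketone dianions by esters and N-methoxy-N-methyl amides and the base-induced aldol aromatisation of 1,3,5-triketones to resorcinols, the classical case being heptane-2,4,6-trione to orcinol. Ring A closes in a 6-(enolendo)-exo-trig aldol of the a6 enolate onto the a5 ketone to give 15, which loses water and enolises to the arene, so the transient stereocentres of 14 and 15 vanish and none needs control. Two selectivities are needed: acylation at the terminal carbon and not at a2 or on oxygen, which the dianion secures because a2 is locked in the chelated enolate, and closure from a6 onto a5 and not from the bridge methylene next to a5 onto a1. For the second the substrate offers two biases: the a1–a2–a3 unit has no substituent at a2 and stays as its chelated, fully enolised enolate, which makes a1 a poor electrophile, whereas the benzyl group at a4 keeps the a3/a5 unit largely in the diketo form and leaves a5 a true ketone. DBU in THF is chosen because it is non-nucleophilic (no retro-Claisen cleavage of the new a4–a5 bond) and aprotic (maximal enolisation of the a1–a3 unit). The excess of the cheap dianion allows for proton transfer from 13 or from an adduct that collapses early, and unchanged 4 should be recoverable. The bias in the closure is a reasoned expectation only, because a5 is also the more hindered of the two terminal carbonyl groups.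

Step 8
Reactants: 16 4,6-bis[4-(benzyloxy)benzyl]-5-(2-{5-(benzyloxy)-2-[4-(benzyloxy)benzyl]phenyl}ethyl)benzene-1,3-diol
Product: 17 2,4-bis[4-(benzyloxy)benzyl]-3-(2-{5-(benzyloxy)-2-[4-(benzyloxy)benzyl]phenyl}ethyl)-5-methoxyphenol
Conditions: MeI (1.0 equiv), K2CO3 (1.1 equiv), acetone, 25 °C; recovered 16 recycled
Reagents that add atoms: iodomethane, CI
Why: Williamson ether synthesis; the two hydroxyls of 16 are related by the mirror plane through a2 and a5, so only one mono-ether can form. A limiting amount of iodomethane should hold back the second alkylation, and unchanged 16 is returned to the step.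

Step 9
Reactants: 17 2,4-bis[4-(benzyloxy)benzyl]-3-(2-{5-(benzyloxy)-2-[4-(benzyloxy)benzyl]phenyl}ethyl)-5-methoxyphenol
Product: 18 2,4-bis(4-hydroxybenzyl)-3-{2-[5-hydroxy-2-(4-hydroxybenzyl)phenyl]ethyl}-5-methoxyphenol (target)
Conditions: H2 (1 atm), 10% Pd/C, EtOAc–MeOH, 25 °C
Reagents that add atoms: none
Why: Hydrogenolysis of four aryl benzyl ethers; the aryl methyl ether and the diarylmethane C–C bonds are inert under these conditions, and the molecule has no stereocentre to disturb.

## Compound list

1 | acetylacetone (pentane-2,4-dione) | CC(=O)CC(=O)C | starting material
2 | 4-(benzyloxy)benzyl chloride, 1-(benzyloxy)-4-(chloromethyl)benzene | ClCc1ccc(OCc2ccccc2)cc1 | starting material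
3 | 6-[4-(benzyloxy)phenyl]hexane-2,4-dione (formed in the flask, not isolated) | CC(=O)CC(=O)CCc1ccc(OCc2ccccc2)cc1 | intermediate
4 | 1,7-bis[4-(benzyloxy)phenyl]heptane-3,5-dione | O=C(CCc1ccc(OCc2ccccc2)cc1)CC(=O)CCc1ccc(OCc2ccccc2)cc1 | intermediate
5 | 2-bromo-4-hydroxybenzaldehyde | O=Cc1ccc(O)cc1Br | starting material
6 | 4-(benzyloxy)-2-bromobenzaldehyde | O=Cc1ccc(OCc2ccccc2)cc1Br | intermediate
7 | 1-(benzyloxy)-4-bromobenzene | Brc1ccc(OCc2ccccc2)cc1 | starting material
8 | 4-(benzyloxy)phenylmagnesium bromide (formed in the flask, not isolated) | Br[Mg]c1ccc(OCc2ccccc2)cc1 | intermediate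
9 | [4-(benzyloxy)-2-bromophenyl][4-(benzyloxy)phenyl]methanol, racemic | OC(c1ccc(OCc2ccccc2)cc1)c1ccc(OCc2ccccc2)cc1Br | intermediate
10 | 4-(benzyloxy)-1-[4-(benzyloxy)benzyl]-2-bromobenzene | Brc1cc(OCc2ccccc2)ccc1Cc1ccc(OCc2ccccc2)cc1 | intermediate
11 | 3-ethoxy-3-oxopropylzinc bromide (THF solution) | CCOC(=O)CC[Zn]Br | starting material
12 | ethyl 3-{5-(benzyloxy)-2-[4-(benzyloxy)benzyl]phenyl}propanoate | CCOC(=O)CCc1cc(OCc2ccccc2)ccc1Cc1ccc(OCc2ccccc2)cc1 | intermediate
13 | 3-{5-(benzyloxy)-2-[4-(benzyloxy)benzyl]phenyl}-N-methoxy-N-methylpropanamide | CON(C)C(=O)CCc1cc(OCc2ccccc2)ccc1Cc1ccc(OCc2ccccc2)cc1 | intermediate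
14 | 1-{5-(benzyloxy)-2-[4-(benzyloxy)benzyl]phenyl}-4-[4-(benzyloxy)benzyl]-9-[4-(benzyloxy)phenyl]nonane-3,5,7-trione, racemic at C4 and partly enolised (formed in the flask, not isolated) | O=C(CCc1cc(OCc2ccccc2)ccc1Cc1ccc(OCc2ccccc2)cc1)C(Cc1ccc(OCc2ccccc2)cc1)C(=O)CC(=O)CCc1ccc(OCc2ccccc2)cc1 | intermediate
15 | 4,6-bis[4-(benzyloxy)benzyl]-5-(2-{5-(benzyloxy)-2-[4-(benzyloxy)benzyl]phenyl}ethyl)-5-hydroxycyclohexane-1,3-dione, mixture of diastereomers (formed in the flask, not isolated) | O=C1CC(=O)C(Cc2ccc(OCc3ccccc3)cc2)C(O)(CCc2cc(OCc3ccccc3)ccc2Cc2ccc(OCc3ccccc3)cc2)C1Cc1ccc(OCc2ccccc2)cc1 | intermediate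
16 | 4,6-bis[4-(benzyloxy)benzyl]-5-(2-{5-(benzyloxy)-2-[4-(benzyloxy)benzyl]phenyl}ethyl)benzene-1,3-diol | Oc1cc(O)c(Cc2ccc(OCc3ccccc3)cc2)c(CCc2cc(OCc3ccccc3)ccc2Cc2ccc(OCc3ccccc3)cc2)c1Cc1ccc(OCc2ccccc2)cc1 | intermediate
17 | 2,4-bis[4-(benzyloxy)benzyl]-3-(2-{5-(benzyloxy)-2-[4-(benzyloxy)benzyl]phenyl}ethyl)-5-methoxyphenol | COc1cc(O)c(Cc2ccc(OCc3ccccc3)cc2)c(CCc2cc(OCc3ccccc3)ccc2Cc2ccc(OCc3ccccc3)cc2)c1Cc1ccc(OCc2ccccc2)cc1 | intermediate
18 | 2,4-bis(4-hydroxybenzyl)-3-{2-[5-hydroxy-2-(4-hydroxybenzyl)phenyl]ethyl}-5-methoxyphenol (achiral) | COc1cc(O)c(Cc2ccc(O)cc2)c(CCc2cc(O)ccc2Cc2ccc(O)cc2)c1Cc1ccc(O)cc1 | target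

## Step count and least certain steps

Total step count: 9. Longest linear sequence: 8 steps (steps 2 to 9, from 5 to 18); step 1 is a one-step branch that joins at step 7.

**Step 7 (key step).** The most likely failure is ring closure in the competing mode. The enolate formed at the bridge methylene next to a5 may attack a1, because a simple ketone enolate is reached more easily than the carbanion at a6 and a1 is the less hindered carbonyl; this would give an isomeric resorcinol. Further losses are possible through proton transfer from the α-methylene of 13 to the dianion, retro-Claisen loss of the new acyl group, and O-cyclisation to a 4-pyranone during the acid finish.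

Fallback (sets out from 10 and 2, returns at 18; ring A is taken from an arene and not made by annulation):
- Commercial 3-hydroxy-5-methoxybenzaldehyde would be benzylated (BnBr, K2CO3, DMF) to 3-(benzyloxy)-5-methoxybenzaldehyde F1.
- Seyferth–Gilbert homologation of F1 (dimethyl (1-diazo-2-oxopropyl)phosphonate, K2CO3, MeOH) would give 1-(benzyloxy)-3-ethynyl-5-methoxybenzene F2.
- Sonogashira coupling of F2 with 10 (PdCl2(MeCN)2, 2-dicyclohexylphosphino-2',4',6'-triisopropylbiphenyl, Cs2CO3, MeCN, 80 °C) would give 4-(benzyloxy)-1-[4-(benzyloxy)benzyl]-2-{[3-(benzyloxy)-5-methoxyphenyl]ethynyl}benzene F3, in which a5 already carries the two bridge carbons and ring B.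
- N-Bromosuccinimide (2 equiv, MeCN, 0 °C) should brominate F3 at a4 and a6, each ortho to one ether and para to the other, to give the ring A dibromide F4; the singly activated rings should react much more slowly.
- Twofold Negishi coupling of F4 with 4-(benzyloxy)benzylzinc chloride F5 (made from 2 with Zn and LiCl in THF; Pd(OAc)2, SPhos, 50 °C) would give the pentabenzyl diarylalkyne F6, which has the complete carbon skeleton.
- Hydrogenation of F6 (H2, Pd/C, EtOAc–MeOH) would saturate the alkyne and cleave the five benzyl ethers to give 18.

**Step 1.** The sequential alkylation in one flask may lose control. The second deprotonation may occur partly at the already substituted methylene of 3, and dianion left from the first stage may be alkylated twice, so a mixture of mono-, bis- and branched products may result.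

Fallback (sets out from 1, returns at 4): boron-templated double aldol condensation of 1 with two equivalents of commercial 4-(benzyloxy)benzaldehyde (B2O3, B(OnBu)3, nBuNH2, EtOAc, 80 °C; aq HCl) would give (1E,6E)-1,7-bis[4-(benzyloxy)phenyl]hepta-1,6-diene-3,5-dione F7. Homogeneous hydrogenation of its two alkenes (H2, RhCl(PPh3)3, benzene–EtOH, 50 °C), which does not cleave benzyl ethers, would give 4.

**Step 5.** Oxidative addition to the electron-rich, ortho-substituted bromide may be slow. Protodezincation or homocoupling of 11 would then use up the zinc reagent, and 10 may be reduced to the debrominated arene.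

Fallback (sets out from 10, returns at 13, so step 6 is not needed): Heck reaction of 10 with commercial N-methoxy-N-methylacrylamide (Pd(OAc)2, P(o-tol)3, NaOAc, DMF, 120 °C) would give (2E)-3-{5-(benzyloxy)-2-[4-(benzyloxy)benzyl]phenyl}-N-methoxy-N-methylprop-2-enamide F8. Saturation of the alkene with H2 and RhCl(PPh3)3, which should cleave neither the benzyl ethers nor the N–O bond, would give 13.

**Step 8.** Over-alkylation is the likely problem. The mono-ether is about as acidic as 16 and is methylated at a similar rate, so a statistical mixture of 16, 17 and the dimethyl ether is expected, and the material that is methylated twice is lost.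

Fallback (sets out from 16, returns at 18): exhaustive methylation (MeI in excess, K2CO3, DMF) would give the dimethyl ether F9, and hydrogenolysis (H2, Pd/C) the tetraphenol dimethyl ether F10. One methyl group would then be removed with NaSEt in DMF at 140 °C. The phenoxide formed on ring A after the first cleavage should stop the second, so the choice is made in a self-limiting dealkylation and not in a statistical alkylation.

## Further compounds

F1 | step 7 | 3-(benzyloxy)-5-methoxybenzaldehyde | COc1cc(C=O)cc(OCc2ccccc2)c1
F2 | step 7 | 1-(benzyloxy)-3-ethynyl-5-methoxybenzene | COc1cc(C#C)cc(OCc2ccccc2)c1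
F3 | step 7 | 4-(benzyloxy)-1-[4-(benzyloxy)benzyl]-2-{[3-(benzyloxy)-5-methoxyphenyl]ethynyl}benzene | COc1cc(OCc2ccccc2)cc(C#Cc2cc(OCc3ccccc3)ccc2Cc2ccc(OCc3ccccc3)cc2)c1
F4 | step 7 | 4-(benzyloxy)-1-[4-(benzyloxy)benzyl]-2-{[3-(benzyloxy)-2,6-dibromo-5-methoxyphenyl]ethynyl}benzene | COc1cc(OCc2ccccc2)c(Br)c(C#Cc2cc(OCc3ccccc3)ccc2Cc2ccc(OCc3ccccc3)cc2)c1Br
F5 | step 7 | 4-(benzyloxy)benzylzinc chloride | Cl[Zn]Cc1ccc(OCc2ccccc2)cc1
F6 | step 7 | 1-(benzyloxy)-2,4-bis[4-(benzyloxy)benzyl]-3-({5-(benzyloxy)-2-[4-(benzyloxy)benzyl]phenyl}ethynyl)-5-methoxybenzene | COc1cc(OCc2ccccc2)c(Cc2ccc(OCc3ccccc3)cc2)c(C#Cc2cc(OCc3ccccc3)ccc2Cc2ccc(OCc3ccccc3)cc2)c1Cc1ccc(OCc2ccccc2)cc1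
F7 | step 1 | (1E,6E)-1,7-bis[4-(benzyloxy)phenyl]hepta-1,6-diene-3,5-dione | O=C(/C=C/c1ccc(OCc2ccccc2)cc1)CC(=O)/C=C/c1ccc(OCc2ccccc2)cc1
F8 | step 5 | (2E)-3-{5-(benzyloxy)-2-[4-(benzyloxy)benzyl]phenyl}-N-methoxy-N-methylprop-2-enamide | CON(C)C(=O)/C=C/c1cc(OCc2ccccc2)ccc1Cc1ccc(OCc2ccccc2)cc1
F9 | step 8 | 2,4-bis[4-(benzyloxy)benzyl]-3-(2-{5-(benzyloxy)-2-[4-(benzyloxy)benzyl]phenyl}ethyl)-1,5-dimethoxybenzene | COc1cc(OC)c(Cc2ccc(OCc3ccccc3)cc2)c(CCc2cc(OCc3ccccc3)ccc2Cc2ccc(OCc3ccccc3)cc2)c1Cc1ccc(OCc2ccccc2)cc1
F10 | step 8 | 4-(4-hydroxybenzyl)-3-{2-[2,6-bis(4-hydroxybenzyl)-3,5-dimethoxyphenyl]ethyl}phenol | COc1cc(OC)c(Cc2ccc(O)cc2)c(CCc2cc(O)ccc2Cc2ccc(O)cc2)c1Cc1ccc(O)cc1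
A1 | alternative 1 | 4-(benzyloxy)-3-[4-(benzyloxy)benzyl]-6-methoxy-2-(trimethylsilyl)phenyl trifluoromethanesulfonate | COc1cc(OCc2ccccc2)c(Cc2ccc(OCc3ccccc3)cc2)c([Si](C)(C)C)c1OS(=O)(=O)C(F)(F)F
A2 | alternative 1 | methyl 3-[4-(benzyloxy)phenyl]-3-oxopropanoate | COC(=O)CC(=O)c1ccc(OCc2ccccc2)cc1
A3 | alternative 1 | methyl 2-{3-(benzyloxy)-6-[4-(benzyloxy)benzoyl]-2-[4-(benzyloxy)benzyl]-5-methoxyphenyl}acetate | COc1cc(OCc2ccccc2)c(Cc2ccc(OCc3ccccc3)cc2)c(CC(=O)OC)c1C(=O)c1ccc(OCc2ccccc2)cc1
A4 | alternative 2 | 4-(benzyloxy)-2-{2-[5-(benzyloxy)-2-formylphenyl]ethyl}-6-methoxybenzene-1,3-dicarbaldehyde | COc1cc(OCc2ccccc2)c(C=O)c(CCc2cc(OCc3ccccc3)ccc2C=O)c1C=O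
A5 | alternative 2 | tris(diarylcarbinol) from threefold addition of 8 to A4, mixture of diastereomers | COc1cc(OCc2ccccc2)c(C(O)c2ccc(OCc3ccccc3)cc2)c(CCc2cc(OCc3ccccc3)ccc2C(O)c2ccc(OCc3ccccc3)cc2)c1C(O)c1ccc(OCc2ccccc2)cc1
A6 | alternative 3 | 1-(benzyloxy)-3-iodo-5-methoxybenzene | COc1cc(I)cc(OCc2ccccc2)c1
A7 | alternative 3 | 4-(benzyloxy)-1-[4-(benzyloxy)benzyl]-2-ethenylbenzene | C=Cc1cc(OCc2ccccc2)ccc1Cc1ccc(OCc2ccccc2)cc1
A8 | alternative 3 | (E)-stilbene with the complete carbon skeleton, pentabenzyl ether | COc1cc(OCc2ccccc2)c(Cc2ccc(OCc3ccccc3)cc2)c(/C=C/c2cc(OCc3ccccc3)ccc2Cc2ccc(OCc3ccccc3)cc2)c1Cc1ccc(OCc2ccccc2)cc1
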